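I wanted to know whether the average chain in this flask, counted over all chains begun, reaches 40 monomer units by 8.0 h, and how long it is at that time.

    free monomer + initiator → living end + monomer in chains (k1 = 0.0011 M⁻¹ s⁻¹)
    free monomer + living end → monomer in chains + living end, rate k2*[living end]*[free monomer] (k2 = 0.0034 M⁻¹ s⁻¹)
    protic impurity + free monomer → quenched substrate (k3 = 8.3 × 10⁻⁴ M⁻¹ s⁻¹)
    2 initiator → spent initiator (k4 = 0.039 M⁻¹ s⁻¹)

free monomer 3.0 M; protic impurity 0.600 M; initiator 110 mM; time 8.0 h

* whether the average number of monomer units in a chain (chains begun, living or dead) reaches 40 by 8.0 h (yes / no)
* average number of monomer units in a chain (chains begun, living or dead) at 8.0 h

- where a step has two of a species, its rate is k times that concentration squared, and two are used at each turn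
- the average divides the monomer in chains by the number of chains begun, living and dead together
- run time (flask): 8.0 h

No step in the scheme removes a living end, so I took the average as monomer in chains divided by a count that grows as the first step consumes initiator, and I froze that count at its end value. Initiator, reckoned at its own charge and that of the free monomer, had a time of about 84.2 s. Free monomer, reckoned with a whole initiator charge of living ends and the impurity as charged, had a time of 19.1 min, which is far longer, so I held it at its charge. Initiation is then first order in initiator and the self-consumption second order, and integrating the two gave 49.3%. This part of the initiator charge that begins a chain, with free monomer frozen at its charge, is my chain share. The other 50.7% of the charge I booked to spent initiator.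

Next I kept the ledger of the free monomer. The impurity has a half-life of 0.077 h with the monomer as charged, much shorter than the run, so I booked its whole charge, 20.0% of the free monomer, to quenched substrate. With the living ends held constant, I let the remainder decay in a pseudo-first-order way, which left 0.397% of the charge free at 8.0 h. That put 79.6% into chains, and dividing by the chain count gave 44.1 units, more than 40, so I committed to yes.

The forecast also said yes, with 46.5 units, higher than my figure, holding that “with no termination that number then stays fixed”.

The flask gave 45.2 units at 8.0 h, so the answer is yes, with 40 reached at 3.28 h. The living end stood at 47.9% of the initiator charge at 0.800 h and at 48.0% at 8.00 h. I used my chain share of 49.3% once more at 4.00 h, when 93.9% of the free monomer had reacted: taking off the 20.0% quenched and dividing by the chains that share begins gave 40.9 units, and the flask then stood at 42.0.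

The constants come from no measurement, and the outcome is calculated.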